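**Retrosynthetic overview**

- Ring A is the sulfated ring (a1 OSO3H, a3 and a5 Br, a6 ether O), ring B the central ring (b1 O to ring A, b2 H, b3–b5 Br, b6 O to ring C), ring C the iodo ring (c1 O, c4 Br, c6 I). The strategy rests on ring B: five of its six carbons are substituted and only b2 bears hydrogen. A formyl carbon on b2 blocks that position, leaves b3, b4 and b5 as the only C–H sites for bromine, and activates a fluoride on b1. It leaves at the end as CO2.
- Late disconnections: O–S (sulfation of the a1 phenol, carried as its methyl ether); the carbon–iodine bond on c6 (from a nitro group through the diazonium salt); C(b2)–H (protodecarboxylation of the acid made from the aldehyde).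
- Ether bonds: a6–O–b1 by SNAr of 4,6-dibromoguaiacol at the formyl-activated C–F; b6–O–c1 by SNAr of the ring B phenoxide on 4-bromo-1-fluoro-2-nitrobenzene. The three C–Br bonds of ring B come from one exhaustive bromination of 2-fluoro-3-hydroxybenzaldehyde.
- No ring is formed in the route; the three benzene rings are bought and joined in the order B, then C, then A.

Key step: step 1

Remark: the target is drawn as the free aryl hydrogen sulfate, so the sulfate is made as its pyridinium salt and protonated at the end; the free acid should be kept cold and dry.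

**Route**

Step 1
Reactants: 1 2-fluoro-3-hydroxybenzaldehyde
Product: 2 4,5,6-tribromo-2-fluoro-3-hydroxybenzaldehyde
Conditions: Br2 (8 equiv), ClCH2CH2Cl, rt; then FeBr3 (30 mol %), 70 °C, sealed tube, dark; aq. NaHSO3
Reagents that add atoms: bromine, BrBr
Why: Three successive electrophilic aromatic substitutions by the arenium-ion mechanism: the hydroxyl on b6 sends the first two bromines to b5 (ortho) and b3 (para) without catalyst, and Br2 polarised by FeBr3 then forces the third onto b4, the last C–H, which lies para to fluorine, between two bromines and meta to both hydroxyl and formyl. The closest known reaction type is the perbromination of phenols and deactivated arenes with excess Br2 and a halide of trivalent iron or aluminium, as in the preparation of pentabromophenol. No ring is closed and no stereocentre is formed. The selectivity needed is completeness together with survival of the aldehyde: b2 is occupied by the formyl carbon and is meta to the hydroxyl, so ipso attack and bromodeformylation are not favoured, and b1 is held by fluorine. Anhydrous conditions in the dark should keep the formyl group from being oxidised through the acyl bromide.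

Step 2
Reactants: 2 4,5,6-tribromo-2-fluoro-3-hydroxybenzaldehyde; 3 4-bromo-1-fluoro-2-nitrobenzene (2 equiv)
Product: 4 4,5,6-tribromo-3-(4-bromo-2-nitrophenoxy)-2-fluorobenzaldehyde
Conditions: K2CO3, DMF, 60 °C, slow addition of 2 to 3
Reagents that add atoms: none
Why: SNAr by addition–elimination: the phenoxide of 2 adds to the fluorine-bearing carbon of 3, activated by the ortho nitro group, and fluoride leaves; the excess of 3 and the slow addition should keep the phenoxide from attacking the more crowded formyl-activated C–F of 4.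

Step 3
Reactants: 5 guaiacol
Product: 6 2,4-dibromo-6-methoxyphenol (4,6-dibromoguaiacol)
Conditions: NBS (2.1 equiv), i-Pr2NH (10 mol %), CH2Cl2, 0 °C → rt
Reagents that add atoms: N-bromosuccinimide, O=C1CCC(=O)N1Br
Why: Amine-catalysed electrophilic aromatic bromination: the free hydroxyl outweighs the methoxy group as director, so bromine should enter ortho and para to OH, while the two carbons activated only by OMe stay untouched at two equivalents.

Step 4
Reactants: 4 4,5,6-tribromo-3-(4-bromo-2-nitrophenoxy)-2-fluorobenzaldehyde; 6 2,4-dibromo-6-methoxyphenol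
Product: 7 4,5,6-tribromo-3-(4-bromo-2-nitrophenoxy)-2-(2,4-dibromo-6-methoxyphenoxy)benzaldehyde
Conditions: Cs2CO3 (1.5 equiv), DMF, rt → 50 °C
Reagents that add atoms: none
Why: SNAr: the caesium phenoxide of 6 adds to b1, where fluoride is the best nucleofuge in the molecule and the Meisenheimer complex is stabilised by the ortho formyl group and the three bromines, giving the a6–O–b1 ether; the C–Br carbons ortho and para to formyl should react far more slowly than C–F.

Step 5
Reactants: 7 4,5,6-tribromo-3-(4-bromo-2-nitrophenoxy)-2-(2,4-dibromo-6-methoxyphenoxy)benzaldehyde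
Product: 8 4,5,6-tribromo-3-(4-bromo-2-nitrophenoxy)-2-(2,4-dibromo-6-methoxyphenoxy)benzoic acid
Conditions: NaClO2, NaH2PO4, 2-methyl-2-butene, t-BuOH/THF/H2O, rt
Reagents that add atoms: sodium chlorite, [Na+].[O-]Cl=O
Why: Pinnick oxidation: chlorous acid adds to the hindered aldehyde and fragments to the acid, and 2-methyl-2-butene traps HOCl so that the anisole ring is not chlorinated; nitro group, aryl bromides and ethers are inert.

Step 6
Reactants: 8 4,5,6-tribromo-3-(4-bromo-2-nitrophenoxy)-2-(2,4-dibromo-6-methoxyphenoxy)benzoic acid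
Product: 9 1,2,3-tribromo-4-(4-bromo-2-nitrophenoxy)-5-(2,4-dibromo-6-methoxyphenoxy)benzene
Conditions: Ag2CO3 (10 mol %), AcOH (5 mol %), DMSO, 120 °C
Reagents that add atoms: none
Why: Silver-catalysed protodecarboxylation: the silver carboxylate of an acid flanked by an ortho bromine and an ortho aryloxy group loses CO2 to an aryl-silver species (monovalent silver) that is protonated by the acid present, a known reaction of doubly ortho-substituted electron-poor benzoic acids that leaves aryl bromides and the nitro group alone.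

Step 7
Reactants: 9 1,2,3-tribromo-4-(4-bromo-2-nitrophenoxy)-5-(2,4-dibromo-6-methoxyphenoxy)benzene
Product: 10 5-bromo-2-[2,3,4-tribromo-6-(2,4-dibromo-6-methoxyphenoxy)phenoxy]aniline
Conditions: Fe powder, AcOH/EtOH, 70 °C
Reagents that add atoms: none
Why: Dissolving-metal (Béchamp-type) reduction: iron in acetic acid reduces the nitro group to the amine by electron transfer without hydrogenolysis of the six aryl bromides, which catalytic hydrogenation would endanger.

Step 8
Reactants: 10 5-bromo-2-[2,3,4-tribromo-6-(2,4-dibromo-6-methoxyphenoxy)phenoxy]aniline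
Product: 12 1,2,3-tribromo-4-(4-bromo-2-iodophenoxy)-5-(2,4-dibromo-6-methoxyphenoxy)benzene, via arenediazonium tosylate 11 (not isolated)
Conditions: p-TsOH·H2O (3 equiv), NaNO2 (2 equiv), KI (2.5 equiv), MeCN/H2O, 10 °C → rt
Reagents that add atoms: potassium iodide, [K+].[I-] (sodium nitrite, O=N[O-].[Na+], and p-toluenesulfonic acid, Cc1ccc(S(=O)(=O)O)cc1, put atoms into 11 only)
Why: Sandmeyer-type iododediazoniation: nitrous acid from NaNO2 and p-TsOH gives the arenediazonium tosylate, which iodide reduces to the aryl radical that is trapped by iodine, so no copper is needed; the two ring B carbons within reach of the radical are fully substituted, so closure to a dibenzofuran is not expected.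

Step 9
Reactants: 12 1,2,3-tribromo-4-(4-bromo-2-iodophenoxy)-5-(2,4-dibromo-6-methoxyphenoxy)benzene
Product: 13 3,5-dibromo-2-[3,4,5-tribromo-2-(4-bromo-2-iodophenoxy)phenoxy]phenol
Conditions: BBr3 (3 equiv), CH2Cl2, −78 → 0 °C; then H2O
Reagents that add atoms: none
Why: Lewis-acid ether cleavage: BBr3 binds the methoxy oxygen and bromide attacks the methyl carbon (SN2), so only the alkyl aryl ether is cut, while the two diaryl ethers, which offer no sp3 carbon, and the aryl halides stay.

Step 10
Reactants: 13 3,5-dibromo-2-[3,4,5-tribromo-2-(4-bromo-2-iodophenoxy)phenoxy]phenol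
Product: 15 bromoiesol B sulfate (3,5-dibromo-2-[3,4,5-tribromo-2-(4-bromo-2-iodophenoxy)phenoxy]phenyl hydrogen sulfate), via pyridinium aryl sulfate 14 (not isolated)
Conditions: SO3·pyridine (5 equiv), pyridine, 50 °C; then sulfonic acid resin (H+ form), MeOH, 0 °C
Reagents that add atoms: sulfur trioxide–pyridine complex, O=S(=O)([O-])[n+]1ccccc1
Why: O-Sulfation of a phenol with the sulfur trioxide–pyridine complex gives the pyridinium aryl sulfate, and cation exchange against H+ in the cold should set the hydrogen sulfate free without hydrolysing the S–O–aryl bond.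

**Compound list**

1 | 2-fluoro-3-hydroxybenzaldehyde | O=Cc1cccc(O)c1F | starting material
2 | 4,5,6-tribromo-2-fluoro-3-hydroxybenzaldehyde | O=Cc1c(Br)c(Br)c(Br)c(O)c1F | intermediate
3 | 4-bromo-1-fluoro-2-nitrobenzene | O=[N+]([O-])c1cc(Br)ccc1F | starting material
4 | 4,5,6-tribromo-3-(4-bromo-2-nitrophenoxy)-2-fluorobenzaldehyde | O=Cc1c(Br)c(Br)c(Br)c(Oc2ccc(Br)cc2[N+](=O)[O-])c1F | intermediate
5 | guaiacol (2-methoxyphenol) | COc1ccccc1O | starting material
6 | 2,4-dibromo-6-methoxyphenol (4,6-dibromoguaiacol) | COc1cc(Br)cc(Br)c1O | intermediate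
7 | 4,5,6-tribromo-3-(4-bromo-2-nitrophenoxy)-2-(2,4-dibromo-6-methoxyphenoxy)benzaldehyde | O=Cc1c(Br)c(Br)c(Br)c(Oc2ccc(Br)cc2[N+](=O)[O-])c1Oc1c(OC)cc(Br)cc1Br | intermediate
8 | 4,5,6-tribromo-3-(4-bromo-2-nitrophenoxy)-2-(2,4-dibromo-6-methoxyphenoxy)benzoic acid | O=C(O)c1c(Br)c(Br)c(Br)c(Oc2ccc(Br)cc2[N+](=O)[O-])c1Oc1c(OC)cc(Br)cc1Br | intermediate
9 | 1,2,3-tribromo-4-(4-bromo-2-nitrophenoxy)-5-(2,4-dibromo-6-methoxyphenoxy)benzene | COc1cc(Br)cc(Br)c1Oc1cc(Br)c(Br)c(Br)c1Oc1ccc(Br)cc1[N+](=O)[O-] | intermediate
10 | 5-bromo-2-[2,3,4-tribromo-6-(2,4-dibromo-6-methoxyphenoxy)phenoxy]aniline | COc1cc(Br)cc(Br)c1Oc1cc(Br)c(Br)c(Br)c1Oc1ccc(Br)cc1N | intermediate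
11 | 5-bromo-2-[2,3,4-tribromo-6-(2,4-dibromo-6-methoxyphenoxy)phenoxy]benzenediazonium p-toluenesulfonate | COc1cc(Br)cc(Br)c1Oc1cc(Br)c(Br)c(Br)c1Oc1ccc(Br)cc1[N+]#N.Cc1ccc(S(=O)(=O)[O-])cc1 | intermediate
12 | 1,2,3-tribromo-4-(4-bromo-2-iodophenoxy)-5-(2,4-dibromo-6-methoxyphenoxy)benzene | COc1cc(Br)cc(Br)c1Oc1cc(Br)c(Br)c(Br)c1Oc1ccc(Br)cc1I | intermediate
13 | 3,5-dibromo-2-[3,4,5-tribromo-2-(4-bromo-2-iodophenoxy)phenoxy]phenol | Oc1cc(Br)cc(Br)c1Oc1cc(Br)c(Br)c(Br)c1Oc1ccc(Br)cc1I | intermediate
14 | pyridinium 3,5-dibromo-2-[3,4,5-tribromo-2-(4-bromo-2-iodophenoxy)phenoxy]phenyl sulfate | [O-]S(=O)(=O)Oc1cc(Br)cc(Br)c1Oc1cc(Br)c(Br)c(Br)c1Oc1ccc(Br)cc1I.c1cc[nH+]cc1 | intermediate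
15 | bromoiesol B sulfate | O=S(=O)(O)Oc1cc(Br)cc(Br)c1Oc1cc(Br)c(Br)c(Br)c1Oc1ccc(Br)cc1I | target

**Step count**

Total: 10 steps. Longest linear sequence: 9 steps (steps 1, 2 and 4 to 10, from 1); step 3 is a one-step branch.

**Steps most likely to fail**

1. Step 1. The third bromination may stall on the deactivated ring at the dibromide stage, or the forcing conditions may oxidise the formyl group through radical formation of the acyl bromide. Fallback: setting out from 1, Br2 (2.2 equiv) in AcOH at rt should stop cleanly at 4,6-dibromo-2-fluoro-3-hydroxybenzaldehyde F1. The last bromine is then delivered by dibromoisocyanuric acid (0.6 equiv) in concentrated H2SO4 at rt. The protonated N-bromoimide is a much stronger electrophile than Br2 with FeBr3, and the ionic medium offers no radical path to the acyl bromide. This returns to the route at 2.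

2. Step 4. The hindered phenoxide may attack the nitro-activated c1 of ring C with loss of the ring B phenoxide (ether exchange), or the formyl-activated C–Br carbons b3 and b5, instead of the crowded C–F carbon b1. Fallback: the order of the two ether formations is reversed, setting out from 2 and 6, so that no nitro-activated ether is present when ring A is attached. Phenol 2 is capped with chloromethyl methyl ether and i-Pr2NEt in CH2Cl2 to give 4,5,6-tribromo-2-fluoro-3-(methoxymethoxy)benzaldehyde F4. SNAr with 6 (Cs2CO3, DMF) gives 4,5,6-tribromo-2-(2,4-dibromo-6-methoxyphenoxy)-3-(methoxymethoxy)benzaldehyde F5. Aqueous HCl in THF frees 4,5,6-tribromo-2-(2,4-dibromo-6-methoxyphenoxy)-3-hydroxybenzaldehyde F6. Its phenoxide is then arylated with 3 (K2CO3, DMF, 80 °C), coming back to the route at 7.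

3. Step 2. The phenoxide of 2 may add to the formyl-activated C–F of product 4 or of a second molecule of 2 instead of to 3, leading to oligomeric ethers. Fallback: the activation is switched off during this coupling by masking the aldehyde. Setting out from 2, ethylene glycol and catalytic p-TsOH in toluene with azeotropic removal of water give 2,3,4-tribromo-5-(1,3-dioxolan-2-yl)-6-fluorophenol F2. SNAr on 3 (K2CO3, DMF, 70 °C) gives 2-[2,3,4-tribromo-5-(4-bromo-2-nitrophenoxy)-6-fluorophenyl]-1,3-dioxolane F3. Hydrolysis with 2 M HCl in THF returns to the route at 4.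

**Further compounds**

F1 | step 1 | 4,6-dibromo-2-fluoro-3-hydroxybenzaldehyde | O=Cc1c(Br)cc(Br)c(O)c1F
F2 | step 2 | 2,3,4-tribromo-5-(1,3-dioxolan-2-yl)-6-fluorophenol | Oc1c(F)c(C2OCCO2)c(Br)c(Br)c1Br
F3 | step 2 | 2-[2,3,4-tribromo-5-(4-bromo-2-nitrophenoxy)-6-fluorophenyl]-1,3-dioxolane | O=[N+]([O-])c1cc(Br)ccc1Oc1c(F)c(C2OCCO2)c(Br)c(Br)c1Br
F4 | step 4 | 4,5,6-tribromo-2-fluoro-3-(methoxymethoxy)benzaldehyde | COCOc1c(F)c(C=O)c(Br)c(Br)c1Br
F5 | step 4 | 4,5,6-tribromo-2-(2,4-dibromo-6-methoxyphenoxy)-3-(methoxymethoxy)benzaldehyde | COCOc1c(Br)c(Br)c(Br)c(C=O)c1Oc1c(OC)cc(Br)cc1Br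
F6 | step 4 | 4,5,6-tribromo-2-(2,4-dibromo-6-methoxyphenoxy)-3-hydroxybenzaldehyde | O=Cc1c(Br)c(Br)c(Br)c(O)c1Oc1c(OC)cc(Br)cc1Br
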